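Cuts: first the CH2–C(=O) bond between the decamethylene chain and the ketone carbon (primary alkylzinc halide + S-ethyl thioester of N-acetyl-L-serine). Then the bond from furan C-5 to the chain (furyllithium + 1,10-dibromodecane). Last the furan ring itself (butenolide from 2,3-dimethylmaleic anhydride and a propyl Grignard reagent).
Enabling feature: the ketone carbon, the NHAc-bearing carbon and the CH2OH carbon are the unchanged C-1, C-2 and C-3 of N-acetyl-L-serine. The ketone carbon can therefore enter as an acyl–sulfur carbon, the one bond of the head group that zerovalent palladium opens. The other partner ends in an unbranched primary CH2 that can carry zinc, and the furan ring, alkylated at all four carbons, offers nothing to either metal.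
Forward: the only ring, the furan, arises first (anhydride, hydroxybutenolide, butenolide, lactol, loss of water). Lithiation at its single ring C–H attaches the C10 chain, and the zincated chain end is joined to the complete, unprotected head group in the last step.
Stereochemistry: the single (S) centre is bought with N-acetyl-L-serine and passes through two base-free steps. The epimerisable, dehydration-prone α-acetamido-β-hydroxy ketone exists only after the final bond is made, and no protecting group is used.

Key step: step 6

Assumption: the butenolide-stage intermediates are carried as racemates, since their ring stereocentres disappear when the furan becomes aromatic.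

Step 1
Reactants: 1 2,3-dimethylmaleic anhydride; 2 n-propylmagnesium chloride
Product: 3 5-hydroxy-3,4-dimethyl-5-propylfuran-2(5H)-one (racemic)
Conditions: 2 (1.05 equiv, Et2O solution) added to 1, THF, −78 to −20 °C; then 1 M HCl
Reagents that add atoms: none
Why: Mono-addition of a Grignard reagent to a symmetrical cyclic anhydride: the first adduct rests as a magnesium carboxylate/alkoxide that is much less electrophilic than 1 at low temperature, so acidification should give the cyclic pseudo-acid 3, whose new stereocentre is racemic and is erased in step 3.

Step 2
Reactants: 3 5-hydroxy-3,4-dimethyl-5-propylfuran-2(5H)-one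
Product: 5 3,4-dimethyl-5-propylfuran-2(5H)-one (racemic), via hydroxy acid 4 (not isolated)
Conditions: NaBH4, EtOH, 0 °C to rt; then 2 M HCl to pH 2, rt
Reagents that add atoms: none
Why: Borohydride reduction of a γ-hydroxybutenolide through its open keto-carboxylate tautomer, followed by acid-induced lactonisation: the (Z) geometry inherited from the ring holds the hydroxyl and carboxyl groups of 4 together so that 5 should close on acidification, and the new stereocentre is racemic and is erased in step 3.

Step 3
Reactants: 5 3,4-dimethyl-5-propylfuran-2(5H)-one
Product: 7 3,4-dimethyl-2-propylfuran, via lactol 6 (not isolated)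
Conditions: i-Bu2AlH (1.1 equiv), CH2Cl2, −78 °C; then 2 M HCl, 0 °C to rt
Reagents that add atoms: none
Why: Half-reduction of the lactone with i-Bu2AlH and acid-catalysed dehydration of the lactol (the standard butenolide-to-furan conversion): the gain of furan aromaticity drives loss of water from 6 and removes both stereocentres.

Step 4
Reactants: 7 3,4-dimethyl-2-propylfuran; 8 1,10-dibromodecane
Product: 10 2-(10-bromodecyl)-3,4-dimethyl-5-propylfuran, via furyllithium 9 (not isolated)
Conditions: n-BuLi (1.05 equiv), THF, 0 °C to rt; solution of 9 added to 8 (3 equiv), THF–DMPU, −20 °C to rt, argon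
Reagents that add atoms: n-butyllithium, [Li]CCCC (its lithium stays only in intermediate 9)
Why: α-Lithiation of a furan and SN2 alkylation: 7 has a single ring C–H, next to oxygen, so deprotonation is regiochemically unambiguous, and inverse addition of 9 to an excess of the symmetrical dibromide should hold back the second substitution.

Step 5
Reactants: 11 N-acetyl-L-serine; 12 ethanethiol
Product: 13 S-ethyl (2S)-2-acetamido-3-hydroxypropanethioate
Conditions: DCC (1.05 equiv), HOBt (1.1 equiv), 12 (3 equiv), THF–DMF, 0 °C to rt, no amine base
Reagents that add atoms: none
Why: Carbodiimide/HOBt thioesterification (a Steglich-type coupling run without DMAP or amine base): the additive intercepts the activated acid before it can cyclise to the oxazolone, the excess thiol should outrun the primary hydroxyl group as acyl acceptor, and the stereocentre of 11 is carried over unchanged.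

Step 6
Reactants: 10 2-(10-bromodecyl)-3,4-dimethyl-5-propylfuran; 13 S-ethyl (2S)-2-acetamido-3-hydroxypropanethioate
Product: 15 N-[(2S)-13-(3,4-dimethyl-5-propylfuran-2-yl)-1-hydroxy-3-oxotridecan-2-yl]acetamide (target), via alkylzinc bromide 14 (not isolated)
Conditions: Zn dust (1.5 equiv, activated with 5 mol % I2), DMA, 80 °C; decanted solution of 14 added over 1 h to 13 (1.2 equiv), PdCl2(PPh3)2 (5 mol %), THF–toluene, 20 °C, argon; aq NH4Cl
Reagents that add atoms: zinc, [Zn] (stays only in intermediate 14)
Why: Fukuyama coupling: zinc inserts into the primary C–Br bond of 10 to give 14, zerovalent palladium (formed from PdCl2(PPh3)2 by a little of 14) adds oxidatively to the acyl C–S bond of 13, thiophilic zinc takes over the ethanethiolate in the transmetalation, and reductive elimination from the acyl(alkyl)palladium species forms the CH2–C(=O) bond. The closest known reaction type is the palladium-catalysed ketone synthesis from S-ethyl thioesters of N-protected α-amino acids and functionalised alkylzinc halides, which runs at room temperature in a neutral medium. No ring is closed and no stereocentre is created; the (S) centre of 13 should be retained because nothing present is basic enough to enolise the thioester or the ketone, or to start loss of the β-hydroxyl group. The selectivity needed is C–S cleavage in preference to the acetamide C–N bond, no addition to the new ketone and no protonolysis of 14 by O–H and N–H: the weak acyl–sulfur bond is the only one the catalyst opens, alkylzinc halides do not add to ketones, and alcohols and secondary amides protonate them far more slowly than the catalysed acyl transfer consumes them when 14 is added slowly. The furan ring, alkylated at all four carbons, has no C–H or C–halogen bond for palladium and meets neither acid nor oxidant. Because this is the last step, the whole head group arrives in one event without protecting groups and the labile ketone meets no further reagent.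

Compound list
1 | 2,3-dimethylmaleic anhydride (3,4-dimethylfuran-2,5-dione) | CC1=C(C)C(=O)OC1=O | starting material
2 | n-propylmagnesium chloride | CCC[Mg]Cl | starting material
3 | 5-hydroxy-3,4-dimethyl-5-propylfuran-2(5H)-one (racemic) | CCCC1(O)OC(=O)C(C)=C1C | intermediate
4 | (Z)-4-hydroxy-2,3-dimethylhept-2-enoic acid (racemic, not isolated) | CCCC(O)/C(C)=C(C)\C(=O)O | intermediate
5 | 3,4-dimethyl-5-propylfuran-2(5H)-one (racemic) | CCCC1OC(=O)C(C)=C1C | intermediate
6 | 3,4-dimethyl-5-propyl-2,5-dihydrofuran-2-ol (mixture of diastereomers, not isolated) | CCCC1OC(O)C(C)=C1C | intermediate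
7 | 3,4-dimethyl-2-propylfuran | CCCc1occ(C)c1C | intermediate
8 | 1,10-dibromodecane | BrCCCCCCCCCCBr | starting material
9 | (3,4-dimethyl-5-propylfuran-2-yl)lithium (not isolated) | CCCc1oc([Li])c(C)c1C | intermediate
10 | 2-(10-bromodecyl)-3,4-dimethyl-5-propylfuran | CCCc1oc(CCCCCCCCCCBr)c(C)c1C | intermediate
11 | N-acetyl-L-serine, (S) | CC(=O)N[C@@H](CO)C(=O)O | starting material
12 | ethanethiol | CCS | starting material
13 | S-ethyl (2S)-2-acetamido-3-hydroxypropanethioate | CCSC(=O)[C@H](CO)NC(C)=O | intermediate
14 | [10-(3,4-dimethyl-5-propylfuran-2-yl)decyl]zinc bromide (not isolated) | CCCc1oc(CCCCCCCCCC[Zn]Br)c(C)c1C | intermediate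
15 | N-[(2S)-13-(3,4-dimethyl-5-propylfuran-2-yl)-1-hydroxy-3-oxotridecan-2-yl]acetamide | CCCc1oc(CCCCCCCCCCC(=O)[C@H](CO)NC(C)=O)c(C)c1C | target

Total step count: 6. Longest linear sequence: 5 steps (1, 2, 3, 4, 6).

Steps most likely to fail

Step 6. Protonolysis of the alkylzinc bromide by the free O–H and N–H of the thioester may outrun the catalysed acyl transfer. The acylpalladium species may lose carbon monoxide, and a zinc alkoxide of the product may start retro-aldol cleavage or dehydration. The fallback is a Weinreb ketone synthesis that sets out from 10 and 11 and comes back at 15. Acid 11 is condensed with N,O-dimethylhydroxylamine hydrochloride (EDC·HCl, HOBt, N-methylmorpholine, CH2Cl2–DMF, 0 °C) to (2S)-2-acetamido-3-hydroxy-N-methoxy-N-methylpropanamide F1. Bromide 10 is turned with magnesium turnings in THF into [10-(3,4-dimethyl-5-propylfuran-2-yl)decyl]magnesium bromide F2. F1 is first deprotonated at O–H and N–H with i-PrMgCl (2 equiv, THF, −20 °C) as a sacrificial base and then treated with F2. N-Methoxy chelation should prevent a second addition, the amidate next to the stereocentre should disfavour enolisation, and aqueous NH4Cl should release 15.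

Step 5. Cyclisation of the activated N-acetyl amino acid to the oxazolone, followed by its enolisation, would erode the configuration. Acyl transfer to the free hydroxyl group would give oligoesters. The fallback avoids any activated acyl derivative; it sets out from 11 (and uses 12) and comes back at 13. The carboxylate of 11 is alkylated (MeI, KHCO3, DMF, rt) to methyl N-acetyl-L-serinate F3. AlMe3 and 12 in CH2Cl2 at 0 °C give dimethylaluminium ethanethiolate F4, taken in excess so that O–H and N–H are also covered. F4 should convert the ester F3 into 13 by aluminium thiolate ester-to-thioester exchange.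

Step 4. A second substitution at the far end of the dibromide, slow SN2 reaction of the hindered furyllithium and competing dehydrobromination may all cut into the monobromide. The fallback installs the chain at the lactone carbonyl before aromatisation. It sets out from 5, bypasses step 3 as well, and comes back at 10. 10-Bromodecan-1-ol is silylated (TBSCl, imidazole, CH2Cl2) to (10-bromodecyloxy)(tert-butyl)dimethylsilane F5. Magnesium in THF gives [10-(tert-butyldimethylsilyloxy)decyl]magnesium bromide F6. Addition of F6 to 5, promoted by CeCl3 (THF, −78 °C), gives the hemiketal 2-[10-(tert-butyldimethylsilyloxy)decyl]-3,4-dimethyl-5-propyl-2,5-dihydrofuran-2-ol F7. On brief work-up with dilute HCl, F7 should lose water to tert-butyl{[10-(3,4-dimethyl-5-propylfuran-2-yl)decyl]oxy}dimethylsilane F8. Bu4NF in THF gives 10-(3,4-dimethyl-5-propylfuran-2-yl)decan-1-ol F9, and an Appel reaction (CBr4, PPh3, CH2Cl2, 0 °C) gives 10.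

Further compounds
F1 | step 6 | (2S)-2-acetamido-3-hydroxy-N-methoxy-N-methylpropanamide | CON(C)C(=O)[C@H](CO)NC(C)=O
F2 | step 6 | [10-(3,4-dimethyl-5-propylfuran-2-yl)decyl]magnesium bromide | CCCc1oc(CCCCCCCCCC[Mg]Br)c(C)c1C
F3 | step 5 | methyl N-acetyl-L-serinate | COC(=O)[C@H](CO)NC(C)=O
F4 | step 5 | dimethylaluminium ethanethiolate | CCS[Al](C)C
F5 | step 4 | (10-bromodecyloxy)(tert-butyl)dimethylsilane | CC(C)(C)[Si](C)(C)OCCCCCCCCCCBr
F6 | step 4 | [10-(tert-butyldimethylsilyloxy)decyl]magnesium bromide | CC(C)(C)[Si](C)(C)OCCCCCCCCCC[Mg]Br
F7 | step 4 | 2-[10-(tert-butyldimethylsilyloxy)decyl]-3,4-dimethyl-5-propyl-2,5-dihydrofuran-2-ol | CCCC1OC(O)(CCCCCCCCCCO[Si](C)(C)C(C)(C)C)C(C)=C1C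
F8 | step 4 | tert-butyl{[10-(3,4-dimethyl-5-propylfuran-2-yl)decyl]oxy}dimethylsilane | CCCc1oc(CCCCCCCCCCO[Si](C)(C)C(C)(C)C)c(C)c1C
F9 | step 4 | 10-(3,4-dimethyl-5-propylfuran-2-yl)decan-1-ol | CCCc1oc(CCCCCCCCCCO)c(C)c1C
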